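**Plan**
1. Numbering used: oxane O1, C2 (CMe2), C3 (CHBr), C4, C5, C6 (C bearing Me and the cyclohexyl); cyclohexane C1' (on C6), C3' (Br), C4' (Me, Cl).
2. Retrosynthesis: C3–Br ← alkenyl bromide ← C3 ketone ← C3 carboxylate; the two cis methyls on C2 and C6 ← an etheno bridge; then C2–C3 and C5–C6 are cut together, giving a 2-methyl-5-cyclohexylfuran plus a vinylcarbenoid (C3–C4–C5).
3. Enabling feature: O1 flanked by two fully substituted carbons that each carry one of two cis (1,3-diaxial) methyls is a masked furan. Furan O/C2/C5 become O1/C2/C6 and furan C3/C4 become those two methyls, so the oxane is the oxygen-bridged six-membered ring of an 8-oxabicyclo[3.2.1]octadiene.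
4. Forward: (R)-carvone → cis-diol acetonide methyl ketone → furan → formal [4+3] (oxane ring formed) → bridge cut to two methyls → ester → C3 ketone → ring halogens → alkenyl bromide → C3–Br.
5. Stereochemistry: C1' from carvone; C4'–O from anti epoxidation; C3' by SN2 opening of a cyclic sulfate; C4'–Cl by bromonium-directed anti attack; C6 by the auxiliary-controlled furan face in the key step; C3 by hydrogen delivery to the open ring face.

Key step: step 9

The pantolactone auxiliary is used as whichever enantiomer steers the carbenoid to the furan face drawn.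

**Route**

Step 1
Reactants: 1 (R)-carvone
Product: 2 trans-epoxycarvone (oxirane on the ring face opposite to the isopropenyl group)
Conditions: 30% H2O2, NaOH (cat.), MeOH, 0 °C
Reagents that add atoms: hydrogen peroxide, OO
Why: Weitz–Scheffer nucleophilic epoxidation, in which hydroperoxide adds axially to the enone β-carbon anti to the isopropenyl group, so the future C4' oxygen is trans and the methyl cis to the side chain.

Step 2
Reactants: 2 trans-epoxycarvone
Product: 3 (1R,2S,4R)-1-methyl-4-(prop-1-en-2-yl)cyclohexane-1,2-diol (cis-diol with both OH trans to isopropenyl)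
Conditions: LiAlH4, THF, 0 °C → reflux; aqueous NaOH work-up
Reagents that add atoms: none
Why: hydride reduction of an α,β-epoxy ketone followed by reductive oxirane opening; hydride should add to C=O anti to the oxirane C–O bond (Felkin–Anh polar control) and then attack the less substituted oxirane carbon, so the tertiary C–O bond is kept and both oxygens end trans to the side chain.

Step 3
Reactants: 3 cis-diol
Product: 4 acetonide of 3 (cis-fused 2,2-dimethyl-1,3-dioxolane)
Conditions: 2,2-dimethoxypropane, PPTS (cat.), CH2Cl2, rt
Reagents that add atoms: 2,2-dimethoxypropane, COC(C)(C)OC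
Why: acid-catalysed transketalisation of a cis-1,2-diol, which protects both hydroxyls through the basic, carbenoid and radical steps that follow.

Step 4
Reactants: 4 acetonide
Product: 6 methyl ketone 1-(acetonide-protected 3,4-dihydroxy-4-methylcyclohexyl)ethan-1-one, via ozonide 5 (not isolated)
Conditions: O3, CH2Cl2, −78 °C; Me2S, −78 °C → rt
Reagents that add atoms: ozone, [O-][O+]=O
Why: ozonolysis with reductive work-up removes the methylidene carbon of the isopropenyl group, so the carbonyl carbon becomes the future C6 and the methyl the future furan β-carbon; C1' is not touched.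

Step 5
Reactants: 6 methyl ketone
Product: 8 alkynone 1-(protected cyclohexyl)pent-4-yn-1-one, via lithium enolate 7 (not isolated)
Conditions: LDA, THF, −78 °C; propargyl bromide, −78 → −20 °C
Reagents that add atoms: propargyl bromide, C#CCBr
Why: kinetic enolate alkylation (SN2), in which LDA removes a proton from the unhindered methyl and not from the tertiary C1'–H, so the C1' configuration is kept.

Step 6
Reactants: 8 alkynone
Product: 9 furan 2-methyl-5-(protected cyclohexyl)furan
Conditions: PdCl2(MeCN)2 (5 mol%), THF, 60 °C
Reagents that add atoms: none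
Why: palladium-catalysed 5-exo-dig cycloisomerisation of a γ-alkynyl ketone and tautomerisation to the aromatic furan under neutral conditions, so neither the acetonide nor the α-stereocentre C1' is at risk.

Step 7
Reactants: 10 pantolactone of the handedness required in step 9; 11 but-3-enoic acid
Product: 12 pantolactonyl but-3-enoate
Conditions: DCC, DMAP (2 mol%), CH2Cl2, 0 °C
Reagents that add atoms: none
Why: Steglich esterification at low temperature with little DMAP, to keep the β,γ-double bond out of conjugation.

Step 8
Reactants: 12 pantolactonyl but-3-enoate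
Product: 13 pantolactonyl 2-diazobut-3-enoate
Conditions: 4-acetamidobenzenesulfonyl azide, DBU, MeCN, 0 °C; used at once
Reagents that add atoms: 4-acetamidobenzenesulfonyl azide, CC(=O)Nc1ccc(cc1)S(=O)(=O)N=[N+]=[N-]
Why: Regitz diazo transfer to the doubly activated allylic/α-ester position of a β,γ-unsaturated ester gives the vinyldiazoacetate, which is kept cold because it slowly cyclises to a pyrazole.

Step 9
Reactants: 9 furan; 13 pantolactonyl 2-diazobut-3-enoate
Product: 15 pantolactonyl 1-methyl-5-(protected cyclohexyl)-8-oxabicyclo[3.2.1]octa-2,6-diene-2-carboxylate, via divinylcyclopropane 14 (not isolated)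
Conditions: Rh2(O2CC7H15)4 (dirhodium tetraoctanoate, 1 mol%), hexanes, reflux, slow addition of 13
Reagents that add atoms: none
Why: The rhodium vinylcarbenoid from 13 cyclopropanates the methyl-flanked C=C of the furan, making the C2–C3 bond, and the resulting cis-divinylcyclopropane 14 undergoes a Cope rearrangement that makes the C5–C6 bond. The closest known reaction type is the tandem cyclopropanation/Cope (formal [4+3]) reaction of vinyldiazoacetates with 2,5-dialkylfurans. The cyclopropane closes by [2+1] carbene addition, and the oxygen-bridged six-membered ring (the oxane, part of the seven-membered carbocycle) closes by a boat-like [3,3]-sigmatropic shift, which dearomatises the furan. Both new bonds form on one furan face, so the two bridgeheads are cis by necessity; the absolute face (C6) is set by the pantolactone auxiliary on the carbenoid, the remote ring stereocentres having little influence. Site selectivity is needed and should come from sterics, since the carbenoid carbon bonds to the furan carbon bearing methyl and not to the one bearing the secondary cyclohexyl group; this places the ester carbon next to the future CMe2. The endo vinyl geometry required for the Cope step is inherent to donor/acceptor carbenoids, and 2,5-disubstitution suppresses zwitterionic ring-opening of the furan.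

Step 10
Reactants: 15 cycloadduct
Product: 17 diol pantolactonyl cis-2,6-bis(hydroxymethyl)-2-methyl-6-(protected cyclohexyl)-5,6-dihydro-2H-pyran-3-carboxylate, via ozonide 16 (not isolated)
Conditions: O3 (1 equiv, Sudan red 7B indicator), CH2Cl2, −78 °C; NaBH4, MeOH, −78 → −20 °C; AcOH quench
Reagents that add atoms: ozone, [O-][O+]=O
Why: chemoselective ozonolysis of the strained, electron-rich etheno bridge in the presence of the electron-poor enoate, with cold borohydride reduction so that the new alkoxide next to the ester does not lactonise.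

Step 11
Reactants: 17 diol
Product: 18 bis(O-phenyl thionocarbonate) of 17
Conditions: PhOC(S)Cl, pyridine, DMAP (cat.), CH2Cl2, 0 °C → rt
Reagents that add atoms: O-phenyl chlorothionoformate, S=C(Cl)Oc1ccccc1
Why: acylation of both primary neopentyl-type alcohols gives the radical precursors for the Barton–McCombie deoxygenation.

Step 12
Reactants: 18 bis(thionocarbonate)
Product: 19 pantolactonyl 2,2,6-trimethyl-6-(protected cyclohexyl)-5,6-dihydro-2H-pyran-3-carboxylate
Conditions: Bu3SnH (0.5 M), AIBN (cat.), toluene, 110 °C
Reagents that add atoms: none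
Why: Barton–McCombie deoxygenation turns both CH2O groups into the two cis methyls; the high stannane concentration should trap the primary radicals before a 1,2-vinyl shift can occur, and β-alkoxy radicals do not fragment.

Step 13
Reactants: 19 ester
Product: 20 2,2,6-trimethyl-6-(protected cyclohexyl)-5,6-dihydro-2H-pyran-3-carboxylic acid
Conditions: LiOH, THF/H2O, rt; then 1 M HCl to pH 3
Reagents that add atoms: water (as LiOH/H2O), O
Why: saponification of the activated α-acyloxy-lactone ester releases the acid and the auxiliary; the acetonide is stable to base.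

Step 14
Reactants: 20 acid
Product: 24 keto diol 6-(3,4-dihydroxy-4-methylcyclohexyl)-2,2,6-trimethyloxan-3-one, via acyl azide 21 (not isolated), via alkenyl isocyanate 22 (not isolated), via ketone acetonide 23 (not isolated)
Conditions: (PhO)2P(O)N3, Et3N, toluene, rt → 90 °C; then 2 M HCl, THF, 50 °C
Reagents that add atoms: water, O
Why: Curtius rearrangement of an α,β-unsaturated acid gives an alkenyl isocyanate whose acid hydrolysis (carbamic acid, enamine, ketone) excises the carboxyl carbon and leaves the C3 ketone with C4 already at the CH2 level; the same acid removes the acetonide.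

Step 15
Reactants: 24 keto diol
Product: 26 cyclic sulfate of 24, via cyclic sulfite 25 (not isolated)
Conditions: SOCl2, Et3N, CH2Cl2, 0 °C; then RuCl3·xH2O (cat.), NaIO4, MeCN/H2O, 0 °C
Reagents that add atoms: thionyl chloride, O=S(Cl)Cl; sodium periodate, [Na+].[O-]I(=O)(=O)=O
Why: cyclic sulfite formation and ruthenium-catalysed oxidation activate both oxygens of the cis-diol at once; the oxane has no α-hydrogen next to its oxygen and the ketone is inert to the oxidant.

Step 16
Reactants: 26 cyclic sulfate
Product: 28 bromohydrin 6-(3-bromo-4-hydroxy-4-methylcyclohexyl)-2,2,6-trimethyloxan-3-one (Br cis to the C1' substituent), via lithium bromoalkyl sulfate 27 (not isolated)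
Conditions: LiBr, THF, 50 °C; then H2SO4 (cat.), H2O, THF, rt
Reagents that add atoms: lithium bromide, [Li+].[Br-]
Why: SN2 opening of the cyclic sulfate at the secondary carbon C3' inverts the axial C–O into the equatorial C–Br cis to the side chain, and hydrolysis of the tertiary sulfate monoester frees the C4' alcohol without change of configuration.

Step 17
Reactants: 28 bromohydrin
Product: 29 bromochloro ketone 6-[(1R,3R,4R)-3-bromo-4-chloro-4-methylcyclohexyl]-2,2,6-trimethyloxan-3-one
Conditions: HCl (g), ZnCl2 (cat.), CH2Cl2, −20 → 0 °C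
Reagents that add atoms: hydrogen chloride, Cl
Why: SN1 substitution of a tertiary alcohol with neighbouring-group participation; the C4' cation is bridged by the C3' bromine on the face where it already sits, so chloride enters anti and gives the trans-diequatorial bromochloride with axial methyl (net retention at C4').

Step 18
Reactants: 29 bromochloro ketone
Product: 30 alkenyl bromide 3-bromo-6-(3-bromo-4-chloro-4-methylcyclohexyl)-2,2,6-trimethyl-5,6-dihydro-2H-pyran
Conditions: (PhO)3P, Br2, CH2Cl2, −60 °C; then 29, Et3N, −60 °C → reflux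
Reagents that add atoms: bromine, BrBr
Why: conversion of a ketone into the alkenyl bromide with a triphenyl phosphite–bromine reagent; the ketone can enolise only toward C4 because C2 is quaternary, so a single regioisomer is possible.

Step 19
Reactants: 30 alkenyl bromide
Product: 31 deoxycaespitol
Conditions: Mn(dpm)3 [tris(2,2,6,6-tetramethylheptane-3,5-dionato)manganese] (10 mol%), PhSiH3, t-BuOOH, i-PrOH, rt
Reagents that add atoms: none
Why: metal-hydride hydrogen-atom-transfer hydrogenation of an alkenyl halide (Mukaiyama type); H adds to C4 to give the α-bromo radical at C3, and the second hydrogen should arrive at C3 anti to the axial C2 methyl, leaving bromine equatorial (3S) without C–Br hydrogenolysis.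

**Compound list**
1 | (R)-carvone | C=C(C)[C@@H]1CC=C(C)C(=O)C1 | starting material
2 | trans-epoxycarvone (oxirane anti to isopropenyl) | C=C(C)[C@@H]1C[C@H]2O[C@@]2(C)C(=O)C1 | intermediate
3 | (1R,2S,4R)-1-methyl-4-(prop-1-en-2-yl)cyclohexane-1,2-diol | C=C(C)[C@@H]1CC[C@@](C)(O)[C@@H](O)C1 | intermediate
4 | acetonide of 3 | C=C(C)[C@@H]1CC[C@@]2(C)OC(C)(C)O[C@H]2C1 | intermediate
5 | ozonide of 4 (1,2,4-trioxolane, both epimers at the ozonide carbon; not isolated) | CC1(OCOO1)[C@@H]1CC[C@@]2(C)OC(C)(C)O[C@H]2C1 | intermediate
6 | methyl ketone (acetyl on C1' of the acetonide-protected ring) | CC(=O)[C@@H]1CC[C@@]2(C)OC(C)(C)O[C@H]2C1 | intermediate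
7 | lithium enolate of 6 (not isolated) | C=C(O[Li])[C@@H]1CC[C@@]2(C)OC(C)(C)O[C@H]2C1 | intermediate
8 | alkynone, 1-(protected cyclohexyl)pent-4-yn-1-one | C#CCCC(=O)[C@@H]1CC[C@@]2(C)OC(C)(C)O[C@H]2C1 | intermediate
9 | 2-methyl-5-(protected cyclohexyl)furan | Cc1ccc(o1)[C@@H]1CC[C@@]2(C)OC(C)(C)O[C@H]2C1 | intermediate
10 | pantolactone (one enantiomer; its hand is not drawn here or in 12–19) | CC1(C)COC(=O)C1O | starting material
11 | but-3-enoic acid | C=CCC(=O)O | starting material
12 | pantolactonyl but-3-enoate | C=CCC(=O)OC1C(=O)OCC1(C)C | intermediate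
13 | pantolactonyl 2-diazobut-3-enoate | C=CC(=[N+]=[N-])C(=O)OC1C(=O)OCC1(C)C | intermediate
14 | cis-divinylcyclopropane (2-oxabicyclo[3.1.0]hex-3-ene; vinyl endo, ester exo; not isolated) | C[C@]12OC([C@@H]3CC[C@@]4(C)OC(C)(C)O[C@H]4C3)=C[C@H]1[C@]2(C=C)C(=O)OC5C(=O)OCC5(C)C | intermediate
15 | cycloadduct, 8-oxabicyclo[3.2.1]octa-2,6-diene-2-carboxylate (C1 methyl, C5 cyclohexyl) | C[C@]12O[C@]([C@@H]3CC[C@@]4(C)OC(C)(C)O[C@H]4C3)(C=C1)CC=C2C(=O)OC5C(=O)OCC5(C)C | intermediate
16 | ozonide of the etheno bridge of 15 (not isolated) | C[C@]12O[C@]([C@@H]3CC[C@@]4(C)OC(C)(C)O[C@H]4C3)(C6OOC1O6)CC=C2C(=O)OC5C(=O)OCC5(C)C | intermediate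
17 | cis-2,6-bis(hydroxymethyl) dihydropyran ester | C[C@@]1(CO)O[C@]([C@@H]2CC[C@@]3(C)OC(C)(C)O[C@H]3C2)(CO)CC=C1C(=O)OC4C(=O)OCC4(C)C | intermediate
18 | bis(O-phenyl thionocarbonate) of 17 | C[C@@]1(COC(=S)Oc2ccccc2)O[C@]([C@@H]3CC[C@@]4(C)OC(C)(C)O[C@H]4C3)(COC(=S)Oc5ccccc5)CC=C1C(=O)OC6C(=O)OCC6(C)C | intermediate
19 | pantolactonyl 2,2,6-trimethyl-6-(protected cyclohexyl)-5,6-dihydro-2H-pyran-3-carboxylate | CC1(C)O[C@@](C)([C@@H]2CC[C@@]3(C)OC(C)(C)O[C@H]3C2)CC=C1C(=O)OC4C(=O)OCC4(C)C | intermediate
20 | corresponding dihydropyran-3-carboxylic acid | CC1(C)O[C@@](C)([C@@H]2CC[C@@]3(C)OC(C)(C)O[C@H]3C2)CC=C1C(O)=O | intermediate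
21 | acyl azide of 20 (not isolated) | CC1(C)O[C@@](C)([C@@H]2CC[C@@]3(C)OC(C)(C)O[C@H]3C2)CC=C1C(=O)N=[N+]=[N-] | intermediate
22 | alkenyl isocyanate (not isolated) | CC1(C)O[C@@](C)([C@@H]2CC[C@@]3(C)OC(C)(C)O[C@H]3C2)CC=C1N=C=O | intermediate
23 | oxan-3-one with acetonide-protected ring (not isolated) | CC1(C)O[C@@](C)([C@@H]2CC[C@@]3(C)OC(C)(C)O[C@H]3C2)CCC1=O | intermediate
24 | keto diol, 6-(3,4-dihydroxy-4-methylcyclohexyl)-2,2,6-trimethyloxan-3-one | CC1(C)O[C@@](C)([C@@H]2CC[C@@](C)(O)[C@@H](O)C2)CCC1=O | intermediate
25 | cyclic sulfite of 24 (not isolated) | CC1(C)O[C@@](C)([C@@H]2CC[C@@]3(C)OS(=O)O[C@H]3C2)CCC1=O | intermediate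
26 | cyclic sulfate of 24 | CC1(C)O[C@@](C)([C@@H]2CC[C@@]3(C)OS(=O)(=O)O[C@H]3C2)CCC1=O | intermediate
27 | lithium 3'-bromo-4'-sulfate monoester (not isolated) | [Li+].CC1(C)O[C@@](C)([C@@H]2CC[C@@](C)(OS(=O)(=O)[O-])[C@H](Br)C2)CCC1=O | intermediate
28 | bromohydrin (3'-Br equatorial, 4'-OH equatorial, 4'-Me axial) | CC1(C)O[C@@](C)([C@@H]2CC[C@@](C)(O)[C@H](Br)C2)CCC1=O | intermediate
29 | 6-[(1R,3R,4R)-3-bromo-4-chloro-4-methylcyclohexyl]-2,2,6-trimethyloxan-3-one | CC1(C)O[C@@](C)([C@@H]2CC[C@@](C)(Cl)[C@H](Br)C2)CCC1=O | intermediate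
30 | 3-bromo-5,6-dihydro-2H-pyran (alkenyl bromide) | CC1(C)O[C@@](C)([C@@H]2CC[C@@](C)(Cl)[C@H](Br)C2)CC=C1Br | intermediate
31 | deoxycaespitol, (3S,6R)-3-bromo-6-[(1R,3R,4R)-3-bromo-4-chloro-4-methylcyclohexyl]-2,2,6-trimethyloxane | CC1(C)O[C@@](C)([C@@H]2CC[C@@](C)(Cl)[C@H](Br)C2)CC[C@@H]1Br | target

**Count**
Total steps: 19. Longest linear sequence: 17 (steps 1–6 and 9–19).

**Steps most likely to fail**

Step 9. The carbenoid may cyclopropanate the cyclohexyl-flanked double bond of the furan, which gives the regioisomer with the wrong bridgehead configuration, and zwitterionic ring-opening of the furan to trienones may compete. The fallback leaves the cycloaddition and closes the oxane by C–O bond formation. It sets out from 6: addition of 4-methylpent-3-enylmagnesium bromide (CeCl3, THF) gives the tertiary alcohol F1, whose carbinol epimers must be separated. Epoxidation with mCPBA gives the epoxy alcohol F2. Acid-catalysed opening at the tertiary oxirane carbon (CSA, CH2Cl2; the five-membered ether is the expected by-product) gives the oxan-3-ol F3. Oxidation with Dess–Martin periodinane returns to 23, which is hydrolysed to 24 as in the second stage of step 14.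

Step 17. Ionisation of the tertiary alcohol is slowed by the neighbouring bromine, so proton loss from the cation, or opening of the bromonium at the secondary carbon, may outrun the wanted chloride capture. The fallback gives up the stepwise substitution for alkene addition. It sets out from 24: thiocarbonyldiimidazole (toluene, reflux) gives the cyclic thionocarbonate F4. Corey–Winter olefination (P(OMe)3, 110 °C) gives the cyclohexene F5. Bromochlorination (N-bromosuccinimide, benzyltriethylammonium chloride, CH2Cl2, −78 °C) gives the two Markovnikov anti adducts, from which the trans-diequatorial isomer is separated; this is 29.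

Step 2. Hydride may reach the carbonyl of the epoxy ketone from the oxirane face and give the epimeric carbinol, hence the trans-diol. The fallback sets the same two oxygens by hydroxyl-directed epoxidation. It sets out from 1: Luche reduction (NaBH4, CeCl3, MeOH) gives cis-carveol F6. Mitsunobu inversion (4-nitrobenzoic acid, PPh3, DIAD) gives trans-carveyl 4-nitrobenzoate F7, and methanolysis (K2CO3, MeOH) gives trans-carveol F8. Epoxidation with VO(acac)2 and t-BuOOH, syn to the hydroxyl, gives the epoxy alcohol F9, and LiAlH4 opens the oxirane at the secondary carbon to return to 3.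

Further compounds
F1 | step 9 | tertiary alcohol from 6 and the homoprenyl Grignard reagent (needed carbinol epimer) | CC(C)=CCC[C@@](C)(O)[C@@H]1CC[C@@]2(C)OC(C)(C)O[C@H]2C1
F2 | step 9 | epoxy alcohol (both oxirane epimers) | CC1(C)OC1CC[C@@](C)(O)[C@@H]1CC[C@@]2(C)OC(C)(C)O[C@H]2C1
F3 | step 9 | 2,2,6-trimethyl-6-(protected cyclohexyl)oxan-3-ol (both carbinol epimers) | CC1(C)O[C@@](C)([C@@H]2CC[C@@]3(C)OC(C)(C)O[C@H]3C2)CCC1O
F4 | step 17 | cyclic thionocarbonate of 24 | CC1(C)O[C@@](C)([C@@H]2CC[C@@]3(C)OC(=S)O[C@H]3C2)CCC1=O
F5 | step 17 | 2,2,6-trimethyl-6-(4-methylcyclohex-3-en-1-yl)oxan-3-one | CC1(C)O[C@@](C)([C@@H]2CCC(C)=CC2)CCC1=O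
F6 | step 2 | cis-carveol | C=C(C)[C@@H]1CC=C(C)[C@H](O)C1
F7 | step 2 | trans-carveyl 4-nitrobenzoate | C=C(C)[C@@H]1CC=C(C)[C@@H](OC(=O)c2ccc(cc2)[N+](=O)[O-])C1
F8 | step 2 | trans-carveol | C=C(C)[C@@H]1CC=C(C)[C@@H](O)C1
F9 | step 2 | epoxy alcohol (oxirane syn to hydroxyl, both anti to isopropenyl) | C=C(C)[C@@H]1C[C@H]2O[C@@]2(C)[C@@H](O)C1
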